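**Retrosynthetic overview**

1. The cyclohexene ring (C1, C2, C3, C11', C13', C5) is opened, after removal of the C1 hydroxyl, by a retro-[4+2] (C5–C13' and C3–C11'). This gives 8-epi-xanthatin (7R,8R,10S) as the diene and an α-methylene lactone enol triflate of the mirror-image series (7'S,8'S,10'R) as the dienophile.
2. Each half is traced back (side chain by Heck reaction, exo-methylene by Horner–Wadsworth–Emmons olefination, C10 methyl and C1 carbonyl by enone chemistry) to a phosphono lactone. Its lactone ring is made in one operation from meso-cis-cyclohept-2-ene-1,4-diyl diacetate and (diethoxyphosphoryl)acetic acid by a palladium-catalysed tandem allylic C-/O-alkylation.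
3. Feature used: in the primed half the γ-lactone is cis-fused across C7'–C8' of the seven-membered ring (O on C8', the later spiro carbon C11' on C7') and the neighbouring C9'–C10' can be carried as an alkene. That ring is therefore a cis-cyclohept-2-ene-1,4-diyl unit that is meso before the lactone is on, and since the other half holds the same unit in mirror-image form, both enantiotopic ends of one meso diacetate are used.
4. Order of ring formation: seven-membered rings bought (cycloheptadiene); γ-lactones (key step, once per enantiomeric series with enantiomeric ligands); cyclohexene ring (Diels–Alder); then C1–OH and the dienone side chain.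

Key step: step 2

Remark on numbering: xanthane numbering is used (C1, C5–C10 seven-membered ring; C11–C13 lactone carbons; C2–C4 and C15 side chain). Primed numbers belong to the half that carries the spiro lactone and the dienone.

Assumption: the (S,S)-ligand is written for the 7'S,8'S series and the (R,R)-ligand for the 7R,8R series. If the sense of induction is the opposite, the two ligands are exchanged, since both series are needed.

**Route**

Step 1
Reactants: 1 cyclohepta-1,3-diene
Product: 2 meso-cis-cyclohept-2-ene-1,4-diyl diacetate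
Conditions: Pd(OAc)2 (5 mol%), LiCl (20 mol%), LiOAc, p-benzoquinone (2 equiv), AcOH, 25 °C
Reagents that add atoms: acetic acid, CC(=O)O
Why: Divalent-palladium-catalysed 1,4-diacetoxylation of a conjugated diene, in which trans-acetoxypalladation gives a π-allyl complex that, with chloride present, is attacked by acetate anti to palladium, so that both acetates end cis and the product is meso (no absolute configuration is created).

Step 2
Reactants: 2 meso-cis-cyclohept-2-ene-1,4-diyl diacetate; 3 (diethoxyphosphoryl)acetic acid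
Product: 5 diethyl [(3aR,8aS)-2-oxo-3,3a,4,5,6,8a-hexahydro-2H-cyclohepta[b]furan-3-yl]phosphonate, via monoalkylated allylic acetate 4 (not isolated)
Conditions: 3, LiN(SiMe3)2 (2.0 equiv), THF, −78 to 0 °C; then 2, [Pd(C3H5)Cl]2 (2.5 mol%), (S,S)-DACH-phenyl bisphosphine ligand (N,N'-[(1S,2S)-cyclohexane-1,2-diyl]bis[2-(diphenylphosphanyl)benzamide], 7.5 mol%), THF, 0 to 40 °C
Reagents that add atoms: none
Why: Proposed new method: zerovalent palladium with the chiral ligand ionises one of the two enantiotopic allylic acetates of 2, the phosphonate-stabilised carbon of the dianion of 3 attacks the allyl terminus anti to palladium (C7'–C11' bond, net retention), and ionisation of the second acetate in 4 gives a new π-allyl complex whose near terminus is captured by the pendant carboxylate, again anti to palladium (O–C8' bond); the closest known reaction types are the palladium-catalysed [3+2] annulation of meso-2-ene-1,4-diyl diesters with C,O-ambident nucleophiles (C-allylation followed by O-allylation) and the palladium-catalysed lactonisation of allylic acetates that carry a carboxylic acid. The lactone ring closes by a 5-exo attack of oxygen on the allyl terminus next to C7', which leaves C9'=C10' outside the new ring. C7' is set by the ligand-controlled choice between the enantiotopic leaving groups together with double inversion, and C8' follows from the second net retention, which forces the cis ring fusion; C11' is left as a mixture and is made planar later. The step needs C- before O-allylation, O- and not C-closure in the second stage, and a five- and not a seven-membered closure: carboxylate O-allylation is reversible under palladium whereas C-allylation is not, the two equivalents of base are used up after the first alkylation so that the carboxylate is the only anion left, a vinylcyclopropane formed through carbon would be reopened by the catalyst, and only C8' is within reach of the tethered carboxylate for an unstrained ring. The product is itself an allylic lactone, but its reionisation can only return the same cis-fused ring.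

Step 3
Reactants: 5 diethyl [(3aR,8aS)-2-oxo-3,3a,4,5,6,8a-hexahydro-2H-cyclohepta[b]furan-3-yl]phosphonate
Product: 6 diethyl [(3aR,8aS)-2,6-dioxo-3,3a,4,5,6,8a-hexahydro-2H-cyclohepta[b]furan-3-yl]phosphonate
Conditions: Rh2(cap)4 (dirhodium tetrakis(caprolactamate), 1 mol%), t-BuOOH (70% in water, 5 equiv), 1,2-dichloroethane, 40 °C
Reagents that add atoms: tert-butyl hydroperoxide, CC(C)(C)OO
Why: Kharasch–Sosnovsky-type allylic C–H oxidation by tert-butylperoxyl radicals should turn the only allylic methylene (C1') into the ketone, because the other allylic hydrogen (on C8') is tertiary and deactivated by the acyloxy group and the allyl radical should be trapped at the terminus remote from that group; no stereocentre is formed.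

Step 4
Reactants: 6 diethyl [(3aR,8aS)-2,6-dioxo-3,3a,4,5,6,8a-hexahydro-2H-cyclohepta[b]furan-3-yl]phosphonate
Product: 7 diethyl [(3aR,8aR)-7-iodo-2,6-dioxo-3,3a,4,5,6,8a-hexahydro-2H-cyclohepta[b]furan-3-yl]phosphonate
Conditions: I2 (1.5 equiv), pyridine/CH2Cl2 (1:1), 0 to 25 °C
Reagents that add atoms: iodine, II
Why: α-Iodination of an enone by a Baylis–Hillman-type addition–elimination (pyridine adds to C9', the enolate is iodinated, pyridine leaves) puts iodine on C10', the only enone α-carbon; no stereocentre is formed.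

Step 5
Reactants: 7 diethyl [(3aR,8aR)-7-iodo-2,6-dioxo-3,3a,4,5,6,8a-hexahydro-2H-cyclohepta[b]furan-3-yl]phosphonate
Product: 8 diethyl [(3aR,8aS)-7-methyl-2,6-dioxo-3,3a,4,5,6,8a-hexahydro-2H-cyclohepta[b]furan-3-yl]phosphonate
Conditions: Me4Sn (2 equiv), Pd2(dba)3 (2.5 mol%), AsPh3 (10 mol%), CuI (10 mol%), NMP, 60 °C
Reagents that add atoms: tetramethylstannane, C[Sn](C)(C)C
Why: Stille coupling of an α-iodoenone installs the C10' methyl group, oxidative addition into the C–I bond being much faster than ionisation of the allylic lactone; no stereocentre is formed.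

Step 6
Reactants: 8 diethyl [(3aR,8aS)-7-methyl-2,6-dioxo-3,3a,4,5,6,8a-hexahydro-2H-cyclohepta[b]furan-3-yl]phosphonate
Product: 9 diethyl [(3aR,7R,8aS)-7-methyl-2,6-dioxooctahydro-2H-cyclohepta[b]furan-3-yl]phosphonate
Conditions: H2 (1 atm), Rh/Al2O3 (5 wt%), EtOAc, 25 °C
Reagents that add atoms: none
Why: Heterogeneous hydrogenation of the enone double bond should deliver hydrogen to C9'/C10' from the convex face of the cis-fused bicycle, anti to the allylic C8'–O bond and the lactone ring, which places the methyl group cis to the lactone (10'R); rhodium on alumina is chosen to limit hydrogenolysis of the allylic C–O bond.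

Step 7
Reactants: 9 diethyl [(3aR,7R,8aS)-7-methyl-2,6-dioxooctahydro-2H-cyclohepta[b]furan-3-yl]phosphonate
Product: 10 (3aR,7R,8aS)-3-(diethoxyphosphoryl)-7-methyl-2-oxo-3,3a,4,7,8,8a-hexahydro-2H-cyclohepta[b]furan-6-yl trifluoromethanesulfonate
Conditions: KN(SiMe3)2 (2.2 equiv), THF, −78 °C; PhNTf2 (1.2 equiv), −78 to −20 °C
Reagents that add atoms: N-phenylbis(trifluoromethanesulfonimide), O=S(=O)(N(c1ccccc1)S(=O)(=O)C(F)(F)F)C(F)(F)F
Why: Kinetic enolate O-triflation, in which the first equivalent of base protects the phosphonate α-C–H as its anion and the second removes a proton from the less hindered C5' methylene and not from the methine C10', so that the enol triflate forms towards C5' and the C10' stereocentre is not touched.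

Step 8
Reactants: 10 (3aR,7R,8aS)-3-(diethoxyphosphoryl)-7-methyl-2-oxo-3,3a,4,7,8,8a-hexahydro-2H-cyclohepta[b]furan-6-yl trifluoromethanesulfonate
Product: 11 (3aS,7R,8aS)-7-methyl-3-methylidene-2-oxo-3,3a,4,7,8,8a-hexahydro-2H-cyclohepta[b]furan-6-yl trifluoromethanesulfonate
Conditions: aqueous HCHO (37%, 5 equiv), K2CO3 (2 equiv), THF, 0 to 25 °C
Reagents that add atoms: formaldehyde, C=O
Why: Horner–Wadsworth–Emmons olefination of the α-phosphono lactone with formaldehyde gives the α-methylene lactone and erases the C11' stereocentre, the enol triflate being stable to carbonate.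

Step 9
Reactants: 2 meso-cis-cyclohept-2-ene-1,4-diyl diacetate; 3 (diethoxyphosphoryl)acetic acid
Product: 13 diethyl [(3aS,8aR)-2-oxo-3,3a,4,5,6,8a-hexahydro-2H-cyclohepta[b]furan-3-yl]phosphonate, via monoalkylated allylic acetate 12 (not isolated)
Conditions: 3, LiN(SiMe3)2 (2.0 equiv), THF, −78 to 0 °C; then 2, [Pd(C3H5)Cl]2 (2.5 mol%), (R,R)-DACH-phenyl bisphosphine ligand (7.5 mol%), THF, 0 to 40 °C
Reagents that add atoms: none
Why: Proposed new method: the same tandem allylic C-alkylation/O-lactonisation as in step 2 (ionisation, anti attack of the phosphonate carbanion, second ionisation, 5-exo capture by the carboxylate; closest known types are the palladium-catalysed [3+2] annulation of meso-2-ene-1,4-diyl diesters with C,O-ambident nucleophiles and the palladium-catalysed lactonisation of allylic acetates), run with the enantiomeric ligand so that the other enantiotopic acetate leaves first and C7 and C8 are set in the mirror-image sense with the same cis fusion.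

Step 10
Reactants: 13 diethyl [(3aS,8aR)-2-oxo-3,3a,4,5,6,8a-hexahydro-2H-cyclohepta[b]furan-3-yl]phosphonate
Product: 14 diethyl [(3aS,8aR)-2,6-dioxo-3,3a,4,5,6,8a-hexahydro-2H-cyclohepta[b]furan-3-yl]phosphonate
Conditions: Rh2(cap)4 (1 mol%), t-BuOOH (70% in water, 5 equiv), 1,2-dichloroethane, 40 °C
Reagents that add atoms: tert-butyl hydroperoxide, CC(C)(C)OO
Why: Kharasch–Sosnovsky-type allylic oxidation of the only allylic methylene (C1) to the enone, as in step 3; no stereocentre is formed.

Step 11
Reactants: 14 diethyl [(3aS,8aR)-2,6-dioxo-3,3a,4,5,6,8a-hexahydro-2H-cyclohepta[b]furan-3-yl]phosphonate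
Product: 15 diethyl [(3aS,8aS)-7-iodo-2,6-dioxo-3,3a,4,5,6,8a-hexahydro-2H-cyclohepta[b]furan-3-yl]phosphonate
Conditions: I2 (1.5 equiv), pyridine/CH2Cl2 (1:1), 0 to 25 °C
Reagents that add atoms: iodine, II
Why: Baylis–Hillman-type addition–elimination α-iodination of the enone at C10, as in step 4; no stereocentre is formed.

Step 12
Reactants: 15 diethyl [(3aS,8aS)-7-iodo-2,6-dioxo-3,3a,4,5,6,8a-hexahydro-2H-cyclohepta[b]furan-3-yl]phosphonate
Product: 16 diethyl [(3aS,8aR)-7-methyl-2,6-dioxo-3,3a,4,5,6,8a-hexahydro-2H-cyclohepta[b]furan-3-yl]phosphonate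
Conditions: Me4Sn (2 equiv), Pd2(dba)3 (2.5 mol%), AsPh3 (10 mol%), CuI (10 mol%), NMP, 60 °C
Reagents that add atoms: tetramethylstannane, C[Sn](C)(C)C
Why: Stille coupling of the α-iodoenone installs the C10 methyl group, as in step 5; no stereocentre is formed.

Step 13
Reactants: 16 diethyl [(3aS,8aR)-7-methyl-2,6-dioxo-3,3a,4,5,6,8a-hexahydro-2H-cyclohepta[b]furan-3-yl]phosphonate
Product: 17 diethyl [(3aS,7S,8aR)-7-methyl-2,6-dioxooctahydro-2H-cyclohepta[b]furan-3-yl]phosphonate
Conditions: H2 (1 atm), Rh/Al2O3 (5 wt%), EtOAc, 25 °C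
Reagents that add atoms: none
Why: Heterogeneous hydrogenation from the convex face, anti to the allylic C8–O bond, should place the C10 methyl group cis to the lactone (10S), as in step 6.

Step 14
Reactants: 17 diethyl [(3aS,7S,8aR)-7-methyl-2,6-dioxooctahydro-2H-cyclohepta[b]furan-3-yl]phosphonate
Product: 18 (3aS,7S,8aR)-3-(diethoxyphosphoryl)-7-methyl-2-oxo-3,3a,4,7,8,8a-hexahydro-2H-cyclohepta[b]furan-6-yl trifluoromethanesulfonate
Conditions: KN(SiMe3)2 (2.2 equiv), THF, −78 °C; PhNTf2 (1.2 equiv), −78 to −20 °C
Reagents that add atoms: N-phenylbis(trifluoromethanesulfonimide), O=S(=O)(N(c1ccccc1)S(=O)(=O)C(F)(F)F)C(F)(F)F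
Why: Kinetic enolate O-triflation towards the C5 methylene with the phosphonate carried as its anion, as in step 7; the C10 stereocentre is not touched.

Step 15
Reactants: 18 (3aS,7S,8aR)-3-(diethoxyphosphoryl)-7-methyl-2-oxo-3,3a,4,7,8,8a-hexahydro-2H-cyclohepta[b]furan-6-yl trifluoromethanesulfonate; 19 but-3-en-2-one
Product: 20 diethyl [(3aS,7S,8aR)-7-methyl-2-oxo-6-[(1E)-3-oxobut-1-en-1-yl]-3,3a,4,7,8,8a-hexahydro-2H-cyclohepta[b]furan-3-yl]phosphonate
Conditions: Pd(OAc)2 (5 mol%), PPh3 (10 mol%), Et3N (2 equiv), 19 (5 equiv), DMF, 60 °C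
Reagents that add atoms: none
Why: Heck reaction of the enol triflate with methyl vinyl ketone, in which syn-carbopalladation and syn-β-hydride elimination give the (E)-dienone; no stereocentre is involved, and the product has a diene but no dienophile.

Step 16
Reactants: 20 diethyl [(3aS,7S,8aR)-7-methyl-2-oxo-6-[(1E)-3-oxobut-1-en-1-yl]-3,3a,4,7,8,8a-hexahydro-2H-cyclohepta[b]furan-3-yl]phosphonate
Product: 21 8-epi-xanthatin
Conditions: aqueous HCHO (37%, 5 equiv), K2CO3 (2 equiv), THF, 0 to 25 °C
Reagents that add atoms: formaldehyde, C=O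
Why: Horner–Wadsworth–Emmons olefination with formaldehyde unveils the α-methylene lactone last and erases the C11 stereocentre.

Step 17
Reactants: 21 8-epi-xanthatin; 11 (3aS,7R,8aS)-7-methyl-3-methylidene-2-oxo-3,3a,4,7,8,8a-hexahydro-2H-cyclohepta[b]furan-6-yl trifluoromethanesulfonate
Product: 22 exo Diels–Alder adduct (3S,5S,7R,8R,10S,11'R,7'S,8'S,10'R)
Conditions: 11 (3 equiv), BHT (5 mol%), toluene (3 M), 100 °C, sealed tube, dark
Reagents that add atoms: none
Why: Thermal intermolecular Diels–Alder reaction in the head-to-tail sense of xanthanolide dimers, in which the large HOMO coefficient at C5 pairs with the methylene carbon C13' so that C5–C13' and C3–C11' form; the diene should react on the face away from the body of its seven-membered ring, that is syn to the pseudo-axial C10 methyl that allylic strain with C2–H enforces (sets C5), the methylene lactone on its convex face syn to H7' (sets C11' relative to C7') and through the transition state with the lactone carbonyl exo as usual for α-substituted acrylates (sets C11' relative to C5), while 11, which has no diene, is used in excess to outrun self-dimerisation of 21, and C3 forms as a transient centre.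

Step 18
Reactants: 22 exo Diels–Alder adduct (3S,5S,7R,8R,10S,11'R,7'S,8'S,10'R)
Product: 24 C1-hydroxy enone enol triflate (1S,5S,7R,8R,10S,11'R,7'S,8'S,10'R), via tertiary hydroperoxide 23 (not isolated)
Conditions: O2 (1 atm), DBU (0.3 equiv), MeCN, 0 °C; then PPh3 (1.2 equiv)
Reagents that add atoms: dioxygen, O=O
Why: Vinylogous autoxidation, in which DBU removes the C3–H (α to the ketone and allylic) to give the extended enolate over O–C4–C3–C2–C1, oxygen is taken up at the γ-carbon C1 to give the conjugated enone hydroperoxide 23 by axial attack on the face anti to H5 (chair-like, trans ring fusion, the course known for ring-fusion γ-carbons of steroidal dienolates), which sets C1, and triphenylphosphine reduces the O–O bond to the tertiary alcohol; the C3 centre is destroyed.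

Step 19
Reactants: 24 C1-hydroxy enone enol triflate (1S,5S,7R,8R,10S,11'R,7'S,8'S,10'R); 19 but-3-en-2-one
Product: 25 CNP0168949.2
Conditions: Pd(OAc)2 (5 mol%), PPh3 (10 mol%), Et3N (2 equiv), 19 (10 equiv), DMF, 60 °C
Reagents that add atoms: none
Why: Heck reaction of the enol triflate with a large excess of methyl vinyl ketone (to outcompete insertion into the two methylene lactones) gives the (E)-dienone by syn-insertion and syn-β-hydride elimination; no stereocentre is touched.

**Compound list**

1 | cyclohepta-1,3-diene | C1=CC=CCCC1 | starting material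
2 | meso-(1R,4S)-cyclohept-2-ene-1,4-diyl diacetate (cis) | CC(=O)O[C@H]1C=C[C@@H](OC(C)=O)CCC1 | intermediate
3 | (diethoxyphosphoryl)acetic acid | CCOP(=O)(OCC)CC(=O)O | starting material
4 | 2-[(1R,4S)-4-acetoxycyclohept-2-en-1-yl]-2-(diethoxyphosphoryl)acetic acid (formed as its lithium carboxylate; epimers at the phosphonate carbon) | CCOP(=O)(OCC)C(C(=O)O)[C@H]1C=C[C@@H](OC(C)=O)CCC1 | intermediate (not isolated)
5 | diethyl [(3aR,8aS)-2-oxo-3,3a,4,5,6,8a-hexahydro-2H-cyclohepta[b]furan-3-yl]phosphonate (cis-fused; epimers at C3) | CCOP(=O)(OCC)C1C(=O)O[C@H]2C=CCCC[C@@H]12 | intermediate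
6 | diethyl [(3aR,8aS)-2,6-dioxo-3,3a,4,5,6,8a-hexahydro-2H-cyclohepta[b]furan-3-yl]phosphonate | CCOP(=O)(OCC)C1C(=O)O[C@H]2C=CC(=O)CC[C@@H]12 | intermediate
7 | diethyl [(3aR,8aR)-7-iodo-2,6-dioxo-3,3a,4,5,6,8a-hexahydro-2H-cyclohepta[b]furan-3-yl]phosphonate | CCOP(=O)(OCC)C1C(=O)O[C@H]2C=C(I)C(=O)CC[C@@H]12 | intermediate
8 | diethyl [(3aR,8aS)-7-methyl-2,6-dioxo-3,3a,4,5,6,8a-hexahydro-2H-cyclohepta[b]furan-3-yl]phosphonate | CCOP(=O)(OCC)C1C(=O)O[C@H]2C=C(C)C(=O)CC[C@@H]12 | intermediate
9 | diethyl [(3aR,7R,8aS)-7-methyl-2,6-dioxooctahydro-2H-cyclohepta[b]furan-3-yl]phosphonate (methyl cis to the lactone) | CCOP(=O)(OCC)C1C(=O)O[C@H]2C[C@@H](C)C(=O)CC[C@@H]12 | intermediate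
10 | (3aR,7R,8aS)-3-(diethoxyphosphoryl)-7-methyl-2-oxo-3,3a,4,7,8,8a-hexahydro-2H-cyclohepta[b]furan-6-yl trifluoromethanesulfonate | CCOP(=O)(OCC)C1C(=O)O[C@H]2C[C@@H](C)C(OS(=O)(=O)C(F)(F)F)=CC[C@@H]12 | intermediate
11 | (3aS,7R,8aS)-7-methyl-3-methylidene-2-oxo-3,3a,4,7,8,8a-hexahydro-2H-cyclohepta[b]furan-6-yl trifluoromethanesulfonate | C=C1C(=O)O[C@H]2C[C@@H](C)C(OS(=O)(=O)C(F)(F)F)=CC[C@@H]12 | intermediate
12 | 2-[(1S,4R)-4-acetoxycyclohept-2-en-1-yl]-2-(diethoxyphosphoryl)acetic acid (formed as its lithium carboxylate; epimers at the phosphonate carbon) | CCOP(=O)(OCC)C(C(=O)O)[C@@H]1C=C[C@H](OC(C)=O)CCC1 | intermediate (not isolated)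
13 | diethyl [(3aS,8aR)-2-oxo-3,3a,4,5,6,8a-hexahydro-2H-cyclohepta[b]furan-3-yl]phosphonate (cis-fused; epimers at C3) | CCOP(=O)(OCC)C1C(=O)O[C@@H]2C=CCCC[C@H]12 | intermediate
14 | diethyl [(3aS,8aR)-2,6-dioxo-3,3a,4,5,6,8a-hexahydro-2H-cyclohepta[b]furan-3-yl]phosphonate | CCOP(=O)(OCC)C1C(=O)O[C@@H]2C=CC(=O)CC[C@H]12 | intermediate
15 | diethyl [(3aS,8aS)-7-iodo-2,6-dioxo-3,3a,4,5,6,8a-hexahydro-2H-cyclohepta[b]furan-3-yl]phosphonate | CCOP(=O)(OCC)C1C(=O)O[C@@H]2C=C(I)C(=O)CC[C@H]12 | intermediate
16 | diethyl [(3aS,8aR)-7-methyl-2,6-dioxo-3,3a,4,5,6,8a-hexahydro-2H-cyclohepta[b]furan-3-yl]phosphonate | CCOP(=O)(OCC)C1C(=O)O[C@@H]2C=C(C)C(=O)CC[C@H]12 | intermediate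
17 | diethyl [(3aS,7S,8aR)-7-methyl-2,6-dioxooctahydro-2H-cyclohepta[b]furan-3-yl]phosphonate (methyl cis to the lactone) | CCOP(=O)(OCC)C1C(=O)O[C@@H]2C[C@H](C)C(=O)CC[C@H]12 | intermediate
18 | (3aS,7S,8aR)-3-(diethoxyphosphoryl)-7-methyl-2-oxo-3,3a,4,7,8,8a-hexahydro-2H-cyclohepta[b]furan-6-yl trifluoromethanesulfonate | CCOP(=O)(OCC)C1C(=O)O[C@@H]2C[C@H](C)C(OS(=O)(=O)C(F)(F)F)=CC[C@H]12 | intermediate
19 | but-3-en-2-one (methyl vinyl ketone) | CC(=O)C=C | starting material
20 | diethyl [(3aS,7S,8aR)-7-methyl-2-oxo-6-[(1E)-3-oxobut-1-en-1-yl]-3,3a,4,7,8,8a-hexahydro-2H-cyclohepta[b]furan-3-yl]phosphonate | CCOP(=O)(OCC)C1C(=O)O[C@@H]2C[C@H](C)C(/C=C/C(C)=O)=CC[C@H]12 | intermediate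
21 | 8-epi-xanthatin, (3aR,7S,8aR)-7-methyl-3-methylidene-6-[(1E)-3-oxobut-1-en-1-yl]-3,3a,4,7,8,8a-hexahydro-2H-cyclohepta[b]furan-2-one | C=C1C(=O)O[C@@H]2C[C@H](C)C(/C=C/C(C)=O)=CC[C@H]12 | intermediate
22 | exo Diels–Alder adduct, (3S,5S,7R,8R,10S,11'R,7'S,8'S,10'R): cyclohexene ring with C1=C2, C3 (H and acetyl), spiro C11', C13' and C5, trans to nothing yet at C1, fused at C1–C5 to the seven-membered ring of the 8-epi-xanthatin half; C11' is the α-carbon of the cis-fused lactone of the enol triflate half | C=C1C(=O)O[C@@H]2C[C@H](C)C3=C[C@H](C(C)=O)[C@]4(C[C@@H]3C[C@H]12)C(=O)O[C@H]1C[C@@H](C)C(OS(=O)(=O)C(F)(F)F)=CC[C@H]14 | intermediate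
23 | C1 hydroperoxide of the C2=C3 enone, (1S,5S,7R,8R,10S,11'R,7'S,8'S,10'R), OOH trans to H5 | C=C1C(=O)O[C@@H]2C[C@H](C)[C@@]3(OO)C=C(C(C)=O)[C@]4(C[C@@H]3C[C@H]12)C(=O)O[C@H]1C[C@@H](C)C(OS(=O)(=O)C(F)(F)F)=CC[C@H]14 | intermediate (not isolated)
24 | C1-hydroxy enone enol triflate, (1S,5S,7R,8R,10S,11'R,7'S,8'S,10'R): the target with OTf on C1' in place of the butenone chain | C=C1C(=O)O[C@@H]2C[C@H](C)[C@@]3(O)C=C(C(C)=O)[C@]4(C[C@@H]3C[C@H]12)C(=O)O[C@H]1C[C@@H](C)C(OS(=O)(=O)C(F)(F)F)=CC[C@H]14 | intermediate
25 | CNP0168949.2, (1S,5S,7R,8R,10S,11'R,7'S,8'S,10'R) | C=C1C(=O)O[C@@H]2C[C@H](C)[C@@]3(O)C=C(C(C)=O)[C@]4(C[C@@H]3C[C@H]12)C(=O)O[C@H]1C[C@@H](C)C(/C=C/C(C)=O)=CC[C@H]14 | target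

**Step count and risks**

Total step count: 19. Longest linear sequence: 12 steps (steps 1, 9–16 and 17–19).

Steps most likely to fail:

1. Step 2 (proposed new method). The second allylic substitution may close through carbon to a vinylcyclopropane or not take place, and a dianionic nucleophile may lower the discrimination between the enantiotopic acetates. The fallback sets out from 2 and comes back at 5. Compound 2 would be monoalkylated with the sodium enolate (NaH) of commercial tert-butyl (diethoxyphosphoryl)acetate under the same catalyst, a Tsuji–Trost desymmetrisation with a stabilised carbanion, to give tert-butyl 2-[(1R,4S)-4-acetoxycyclohept-2-en-1-yl]-2-(diethoxyphosphoryl)acetate F1. Trifluoroacetic acid would then free the acid 4, now isolated. Pd(PPh3)4 with Et3N in THF would close the lactone by intramolecular allylic substitution with the carboxylate, which returns to 5.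

2. Step 9 (proposed new method). The same processes may fail in the mirror-image series. The fallback sets out from 2 and comes back at 13. Monoalkylation of 2 with the sodium enolate of tert-butyl (diethoxyphosphoryl)acetate under the catalyst with the (R,R)-ligand would give tert-butyl 2-[(1S,4R)-4-acetoxycyclohept-2-en-1-yl]-2-(diethoxyphosphoryl)acetate F2. Trifluoroacetic acid would give the acid 12, and Pd(PPh3)4 with Et3N would lactonise it to 13.

3. Step 17. Self-dimerisation of 21 through its own methylene lactone may compete with the cross reaction, conversion may be low, and the facial or exo selectivity may be poor. The fallback sets out from 20 and 11 and comes back at 22. Dienone 20, which has a diene but no dienophile, would be heated with 11 under the conditions of step 17 to give the phosphono lactone Diels–Alder adduct F3. Horner–Wadsworth–Emmons olefination (aqueous HCHO, K2CO3, THF, 0 °C, under argon to keep oxygen from the enolisable C3–H) would then install the methylene group and give 22.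

Further compounds
F1 | step 2 | tert-butyl 2-[(1R,4S)-4-acetoxycyclohept-2-en-1-yl]-2-(diethoxyphosphoryl)acetate | CCOP(=O)(OCC)C(C(=O)OC(C)(C)C)[C@H]1C=C[C@@H](OC(C)=O)CCC1
F2 | step 9 | tert-butyl 2-[(1S,4R)-4-acetoxycyclohept-2-en-1-yl]-2-(diethoxyphosphoryl)acetate | CCOP(=O)(OCC)C(C(=O)OC(C)(C)C)[C@@H]1C=C[C@H](OC(C)=O)CCC1
F3 | step 17 | phosphono lactone Diels–Alder adduct (as 22, with the diethoxyphosphoryl group and H on C11 in place of the methylene group) | CCOP(=O)(OCC)C1C(=O)O[C@@H]2C[C@H](C)C3=C[C@H](C(C)=O)[C@]4(C[C@@H]3C[C@H]12)C(=O)O[C@H]1C[C@@H](C)C(OS(=O)(=O)C(F)(F)F)=CC[C@H]14
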